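**Strategy.** Ring A of the eudesmane core (C1–C5, C10) is disconnected at C3–C4 and C5–C10, the retron of an intramolecular Diels–Alder reaction. The precursor is an acyclic triene made from (R)-α-terpineol: an (E)-α-methyl enone (C4=C5) joined through C6–C9 to a stereodefined tetrasubstituted diene (C10=C1–C2=C3). One cycloaddition closes both rings and sets C4, C5 and C10 from C7 alone. It exploits the cis-1,3 C4/C10 methyl pair and the C4 oxygen next to the ring fusion: the acetyl group on C4 activates the dienophile and later becomes the hydroxyl by Baeyer–Villiger oxidation. The arylisopentyl side chain is then built on C1 through a benzylic cation.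

Key step: step 7

**Remarks and assumptions.**
- Numbering is that of the eudesmanes: decalin C1–C10 (ring A = C1–C5, C10; ring B = C5–C10), C14 = methyl on C10, C15 = methyl on C4, C11 = carbinol carbon on C7, C1' = benzylic carbon on C1. β is the face of the C10 methyl group. "Eudesmane" names imply the trans-decalin with 5α-H, 10β-methyl and the 7β side chain.
- The ylide 11 is taken as purchasable (otherwise it is made from 3-chlorobutan-2-one and PPh3).
- The acetal carbon of 2–10 and C1' of 18 are mixtures of epimers; both centres are removed or reset later.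

**Route**

Step 1
Reactants: 1 (R)-(+)-α-terpineol
Product: 3 methyl lactol ether 4-[(3R)-5-methoxy-2,2-dimethyloxolan-3-yl]butan-2-one, via keto lactol 2 (not isolated)
Conditions: O3, CH2Cl2/MeOH, −78 °C; Me2S; then p-TsOH (cat.), MeOH, rt
Reagents that add atoms: ozone [O-][O+]=O; methanol CO
Why: Ozonolysis of the ring alkene gives the keto aldehyde, which closes onto the tertiary hydroxyl and is fixed as the cyclic methyl acetal (acetalisation), so that the aldehyde (C5) and the C11 hydroxyl are both masked for the basic steps while C7 is untouched.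

Step 2
Reactants: 3 methyl lactol ether
Product: 6 propargylic alcohol 5-[(3R)-5-methoxy-2,2-dimethyloxolan-3-yl]pent-2-yn-1-ol, via enol phosphate 4 (not isolated), via lithium acetylide 5 (not isolated)
Conditions: LiN(i-Pr)2 (1.1 equiv), THF, −78 °C; ClP(O)(OEt)2; LiN(i-Pr)2 (2.3 equiv), −78 °C to rt; (CH2O)n, 0 °C to rt
Reagents that add atoms: formaldehyde (as paraformaldehyde) C=O
Why: Kinetic enolisation at the methyl group, O-phosphorylation and base-induced elimination (Negishi conversion of a methyl ketone into a terminal alkyne) give the acetylide, which adds to formaldehyde; no stereocentre is formed.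

Step 3
Reactants: 6 propargylic alcohol
Product: 8 alkenyl iodide (2E)-2-iodo-5-[(3R)-5-methoxy-2,2-dimethyloxolan-3-yl]-3-methylpent-2-en-1-ol, via alkenylmagnesium bromide 7 (not isolated)
Conditions: MeMgBr (5 equiv), Fe(acac)3 (15 mol %), THF, −78 °C to 0 °C; then I2, −78 °C
Reagents that add atoms: methylmagnesium bromide C[Mg]Br; iodine II
Why: Alkoxide-directed iron-catalysed syn-carbomagnesiation of the propargylic alcohol should put the methyl group on the distal alkyne carbon (C10) and magnesium on the proximal one (C1), and iodinolysis with retention fixes the tetrasubstituted alkene with the chain (C9) cis to CH2OH and the new methyl cis to iodine.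

Step 4
Reactants: 8 alkenyl iodide
Product: 9 dienol (2Z)-2-ethenyl-5-[(3R)-5-methoxy-2,2-dimethyloxolan-3-yl]-3-methylpent-2-en-1-ol
Conditions: vinylboronic acid pinacol ester, Pd(dppf)Cl2 (5 mol %), K3PO4, THF/H2O, 60 °C
Reagents that add atoms: 2-ethenyl-4,4,5,5-tetramethyl-1,3,2-dioxaborolane C=CB1OC(C)(C)C(C)(C)O1
Why: Suzuki–Miyaura coupling proceeds with retention of alkene geometry, so the vinyl group (C2=C3) ends cis to the C10 methyl group and trans to the chain.

Step 5
Reactants: 9 dienol
Product: 10 lactol (2Z)-2-ethenyl-5-[(3R)-5-hydroxy-2,2-dimethyloxolan-3-yl]-3-methylpent-2-en-1-ol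
Conditions: aq. AcOH, THF, 40 °C
Reagents that add atoms: water O
Why: Mild acid hydrolysis of the cyclic methyl acetal frees the lactol (masked C5 aldehyde) under conditions that the primary allylic alcohol should tolerate; no stereocentre of consequence is touched.

Step 6
Reactants: 10 lactol; 11 3-(triphenylphosphoranylidene)butan-2-one
Product: 12 triene (3E,6R,9Z)-10-(hydroxymethyl)-6-(2-hydroxypropan-2-yl)-3,9-dimethyldodeca-3,9,11-trien-2-one
Conditions: PhCO2H (cat.), toluene, 60 °C
Reagents that add atoms: none
Why: Wittig olefination of the open aldehyde form with the stabilised α-methyl ylide should give the (E)-enone (acetyl trans to C6, C15 methyl cis to C6), below the temperature at which the triene cyclises.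

Step 7
Reactants: 12 triene
Product: 13 cycloadduct 4α-acetyl-1-(hydroxymethyl)eudesm-1-en-11-ol (4β-methyl; trans-fused)
Conditions: toluene (0.01 M), BHT, 150 °C, sealed tube
Reagents that add atoms: none
Why: A thermal, concerted but asynchronous [4+2] cycloaddition (type 1 intramolecular Diels–Alder reaction of a 1,7,9-decatriene activated at the dienophile terminus) bonds C5, the β-carbon of the enone, to C10 and C4 to C3. Ring A is closed by the suprafacial [π4s+π2s] addition itself, and ring B at the same time by the C5–C10 bond across the four-carbon tether C6–C9 held in a chair-like array. C4 follows from the (E)-enone, because the acetyl group stays cis to H5 and the C15 methyl cis to C6; C10 follows from the diene geometry, with the chain outside and the methyl group inside. The trans ring fusion (5α-H, 10β-methyl) comes from the transition state with the acetyl group endo and the tether anti, which the hydroxymethyl group on C1 should favour because an internal diene substituent next to the tether clashes with it in the syn (cis-fused) arrangement. The absolute sense comes from C7, whose 2-hydroxypropan-2-yl group sits equatorial on the chair-like tether. The step needs endo/anti over exo/syn selectivity and π-facial control and must outrun a [1,5]-hydrogen shift of the cis-methyl diene; the C1 substituent, the C7 stereocentre and the activating acetyl group are there to secure this.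

Step 8
Reactants: 13 cycloadduct
Product: 14 keto diol 4α-acetyl-1β-(hydroxymethyl)eudesman-11-ol
Conditions: H2 (1 atm), [Ir(cod)(PCy3)(py)]PF6 (5 mol %), CH2Cl2, rt
Reagents that add atoms: none
Why: Homogeneous hydrogenation of the trisubstituted C1=C2 bond should deliver hydrogen from the α face, because the β face is shielded by the C10 and C4 methyl groups, which sets H1 as α and the CH2OH group as β (equatorial).

Step 9
Reactants: 14 keto diol
Product: 15 acetate 4α-acetoxy-1β-(hydroxymethyl)eudesman-11-ol
Conditions: mCPBA, NaHCO3, CH2Cl2, rt to 40 °C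
Reagents that add atoms: 3-chloroperbenzoic acid O=C(OO)c1cccc(Cl)c1
Why: In the Baeyer–Villiger oxidation the fully substituted C4 migrates in preference to methyl and with retention, so the oxygen takes the α position that the acetyl carbon held and the C15 methyl stays β.

Step 10
Reactants: 15 acetate
Product: 16 aldehyde 4α-acetoxy-11-hydroxyeudesmane-1β-carbaldehyde
Conditions: Dess–Martin periodinane, NaHCO3, CH2Cl2, 0 °C to rt
Reagents that add atoms: none
Why: Dess–Martin oxidation affects only the primary alcohol, and the aldehyde sits in the thermodynamically preferred equatorial position on C1, so C1 is not at risk.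

Step 11
Reactants: 16 aldehyde; 17 1,3,5-trimethoxybenzene
Product: 18 benzylic alcohol 4α-acetoxy-1β-[hydroxy(2,4,6-trimethoxyphenyl)methyl]eudesman-11-ol (both C1' epimers)
Conditions: 17, n-BuLi, THF, 0 °C to rt; then 16, −78 °C (2.2 equiv aryllithium); aq. NH4Cl
Reagents that add atoms: none
Why: The aryllithium from directed lithiation of 17 adds to the aldehyde (1,2-addition) far faster than to the hindered tertiary acetate, and the C1' epimer mixture is harmless because C1' is ionised in the next step.

Step 12
Reactants: 18 benzylic alcohol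
Product: 19 alkene 4α-acetoxy-1β-[(1S)-3-methyl-1-(2,4,6-trimethoxyphenyl)but-3-enyl]eudesman-11-ol
Conditions: (2-methylallyl)trimethylsilane (3 equiv), BF3·OEt2 (1.5 equiv), CH2Cl2, −78 °C
Reagents that add atoms: (2-methylallyl)trimethylsilane C=C(C)C[Si](C)(C)C
Why: Ionisation gives a trimethoxyphenyl-stabilised benzylic cation in which 1,3-allylic strain holds the C1–H bond in the cation plane, so the allylsilane (Hosomi–Sakurai-type SN1 allylation) should attack the face anti to the quaternary C10 and set C1' as (S), while the in-plane C1–H is poorly aligned for elimination.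

Step 13
Reactants: 19 alkene
Product: 20 trimethyl ether 4α-acetoxy-1β-[(1S)-3-methyl-1-(2,4,6-trimethoxyphenyl)butyl]eudesman-11-ol
Conditions: H2 (1 atm), 10% Pd/C, EtOAc, rt
Reagents that add atoms: none
Why: Heterogeneous hydrogenation of the 1,1-disubstituted alkene completes the isobutyl group without touching a stereocentre.

Step 14
Reactants: 20 trimethyl ether
Product: 22 dialdehyde 1β-[(1S)-1-(3,5-diformyl-2,4,6-trimethoxyphenyl)-3-methylbutyl]eudesmane-4α,11-diol, via lithium hemiaminal 21 (not isolated)
Conditions: n-BuLi (4.5 equiv), TMEDA, THF, 0 °C; DMF (1.2 equiv), −78 °C to 0 °C; n-BuLi (1.5 equiv), 0 °C; DMF (3 equiv); aq. NH4Cl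
Reagents that add atoms: N,N-dimethylformamide CN(C)C=O
Why: Directed ortho-metalation between two methoxy groups and formylation with DMF is run twice in one flask, the first formyl group staying masked as its lithium hemiaminal, while the first equivalents of butyllithium deprotonate the C11 hydroxyl and cleave the now superfluous C4 acetate; no stereocentre is affected.

Step 15
Reactants: 22 dialdehyde
Product: 23 target
Conditions: 4-MeC6H4SLi (8 equiv), HMPA/toluene, 110 °C; then 1 M HCl
Reagents that add atoms: none
Why: SN2 demethylation by the thiolate at three methyl ethers, each activated by an ortho formyl group, proceeds under basic conditions that spare the two acid-sensitive tertiary alcohols.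

**Compound list**

1 | (R)-(+)-α-terpineol, 2-[(1R)-4-methylcyclohex-3-en-1-yl]propan-2-ol | CC1=CC[C@@H](CC1)C(C)(C)O | starting material
2 | keto lactol, 4-[(3R)-5-hydroxy-2,2-dimethyloxolan-3-yl]butan-2-one | CC(=O)CC[C@@H]1CC(O)OC1(C)C | intermediate (not isolated)
3 | methyl lactol ether, 4-[(3R)-5-methoxy-2,2-dimethyloxolan-3-yl]butan-2-one | CC(=O)CC[C@@H]1CC(OC)OC1(C)C | intermediate
4 | enol phosphate, diethyl 4-[(3R)-5-methoxy-2,2-dimethyloxolan-3-yl]but-1-en-2-yl phosphate | C=C(OP(=O)(OCC)OCC)CC[C@@H]1CC(OC)OC1(C)C | intermediate (not isolated)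
5 | lithium acetylide of (4R)-4-(but-3-ynyl)-2-methoxy-5,5-dimethyloxolane | [Li]C#CCC[C@@H]1CC(OC)OC1(C)C | intermediate (not isolated)
6 | propargylic alcohol, 5-[(3R)-5-methoxy-2,2-dimethyloxolan-3-yl]pent-2-yn-1-ol | OCC#CCC[C@@H]1CC(OC)OC1(C)C | intermediate
7 | alkenylmagnesium bromide (bromomagnesium alkoxide) from syn-methylmagnesiation of 6 | Br[Mg]OC/C([Mg]Br)=C(/C)CC[C@@H]1CC(OC)OC1(C)C | intermediate (not isolated)
8 | alkenyl iodide, (2E)-2-iodo-5-[(3R)-5-methoxy-2,2-dimethyloxolan-3-yl]-3-methylpent-2-en-1-ol | OC/C(I)=C(/C)CC[C@@H]1CC(OC)OC1(C)C | intermediate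
9 | dienol, (2Z)-2-ethenyl-5-[(3R)-5-methoxy-2,2-dimethyloxolan-3-yl]-3-methylpent-2-en-1-ol | OC/C(C=C)=C(/C)CC[C@@H]1CC(OC)OC1(C)C | intermediate
10 | lactol, (2Z)-2-ethenyl-5-[(3R)-5-hydroxy-2,2-dimethyloxolan-3-yl]-3-methylpent-2-en-1-ol | OC/C(C=C)=C(/C)CC[C@@H]1CC(O)OC1(C)C | intermediate
11 | 3-(triphenylphosphoranylidene)butan-2-one | CC(=O)C(C)=P(c1ccccc1)(c1ccccc1)c1ccccc1 | starting material
12 | triene, (3E,6R,9Z)-10-(hydroxymethyl)-6-(2-hydroxypropan-2-yl)-3,9-dimethyldodeca-3,9,11-trien-2-one | OC/C(C=C)=C(/C)CC[C@H](C/C=C(\C)C(C)=O)C(C)(C)O | intermediate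
13 | cycloadduct, 4α-acetyl-1-(hydroxymethyl)eudesm-1-en-11-ol (4β-methyl, 5α-H, 10β-methyl) | OCC1=CC[C@@](C)(C(C)=O)[C@@H]2C[C@H](C(C)(C)O)CC[C@]21C | intermediate
14 | keto diol, 4α-acetyl-1β-(hydroxymethyl)eudesman-11-ol | OC[C@@H]1CC[C@@](C)(C(C)=O)[C@@H]2C[C@H](C(C)(C)O)CC[C@]21C | intermediate
15 | acetate, 4α-acetoxy-1β-(hydroxymethyl)eudesman-11-ol | OC[C@@H]1CC[C@@](C)(OC(C)=O)[C@@H]2C[C@H](C(C)(C)O)CC[C@]21C | intermediate
16 | aldehyde, 4α-acetoxy-11-hydroxyeudesmane-1β-carbaldehyde | O=C[C@@H]1CC[C@@](C)(OC(C)=O)[C@@H]2C[C@H](C(C)(C)O)CC[C@]21C | intermediate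
17 | 1,3,5-trimethoxybenzene | COc1cc(OC)cc(OC)c1 | starting material
18 | benzylic alcohol, 4α-acetoxy-1β-[hydroxy(2,4,6-trimethoxyphenyl)methyl]eudesman-11-ol (C1' epimers) | OC(c1c(OC)cc(OC)cc1OC)[C@@H]1CC[C@@](C)(OC(C)=O)[C@@H]2C[C@H](C(C)(C)O)CC[C@]21C | intermediate
19 | alkene, 4α-acetoxy-1β-[(1S)-3-methyl-1-(2,4,6-trimethoxyphenyl)but-3-enyl]eudesman-11-ol | C=C(C)C[C@H](c1c(OC)cc(OC)cc1OC)[C@@H]1CC[C@@](C)(OC(C)=O)[C@@H]2C[C@H](C(C)(C)O)CC[C@]21C | intermediate
20 | trimethyl ether, 4α-acetoxy-1β-[(1S)-3-methyl-1-(2,4,6-trimethoxyphenyl)butyl]eudesman-11-ol | CC(C)C[C@H](c1c(OC)cc(OC)cc1OC)[C@@H]1CC[C@@](C)(OC(C)=O)[C@@H]2C[C@H](C(C)(C)O)CC[C@]21C | intermediate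
21 | lithium hemiaminal of the monoformyl compound (trilithium salt) | CC(C)C[C@H](c1c(OC)cc(OC)c(C(O[Li])N(C)C)c1OC)[C@@H]1CC[C@@](C)(O[Li])[C@@H]2C[C@H](C(C)(C)O[Li])CC[C@]21C | intermediate (not isolated)
22 | dialdehyde, 1β-[(1S)-1-(3,5-diformyl-2,4,6-trimethoxyphenyl)-3-methylbutyl]eudesmane-4α,11-diol | CC(C)C[C@H](c1c(OC)c(C=O)c(OC)c(C=O)c1OC)[C@@H]1CC[C@@](C)(O)[C@@H]2C[C@H](C(C)(C)O)CC[C@]21C | intermediate
23 | target | CC(C)C[C@H](c1c(O)c(C=O)c(O)c(C=O)c1O)[C@@H]1CC[C@@](C)(O)[C@@H]2C[C@H](C(C)(C)O)CC[C@]21C | target

**Step count.** 15 steps in total; the longest linear sequence is 15 steps (1 to 23).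

**Steps most likely to fail**

Step 7 (key cycloaddition). At the temperature needed, the cis-methyl diene may undergo a [1,5]-hydrogen shift, the tertiary hydroxyl may add to the enone, or the exo/syn pathway may compete and lead to the cis-fused decalin. The fallback sets out from 12 and comes back at 13, and it replaces thermal activation by Lewis-acid activation of a protected triene. Both hydroxyls of 12 are silylated (Et3SiOTf, 2,6-lutidine, CH2Cl2, −78 °C) to give the bis(triethylsilyl) ether of triene 12 F1. The enone is then activated with Me2AlCl (CH2Cl2, −78 to −20 °C), which should allow a far lower temperature and strengthen the endo preference, to give the bis(triethylsilyl) ether of cycloadduct 13 F2. HF·pyridine in THF returns 13.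

Step 12 (allylation at C1'). The facial selectivity at the benzylic cation may be poor, or the cation may lose the C1 proton to form the styrene.

Step 3 (carbomagnesiation). Regiocontrol of the methyl transfer may be incomplete, or the alkenylmagnesium may be protonated before it is iodinated. The fallback sets out from 3 and comes back at 8, and it replaces the directed carbomagnesiation by carbocupration of a polarised alkyne. Acetylide 5 is generated as in step 2 but quenched with methyl chloroformate to give the ynoate methyl 5-[(3R)-5-methoxy-2,2-dimethyloxolan-3-yl]pent-2-ynoate F3. Me2CuLi (THF, −78 °C) adds syn with methyl at the β-carbon, and iodine traps the alkenylcopper with retention to give the iodo enoate methyl (2E)-2-iodo-5-[(3R)-5-methoxy-2,2-dimethyloxolan-3-yl]-3-methylpent-2-enoate F4. Reduction with i-Bu2AlH (CH2Cl2, −78 °C) gives 8.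

**Further compounds**

F1 | step 7 | bis(triethylsilyl) ether of triene 12 | CC[Si](CC)(CC)OC/C(C=C)=C(/C)CC[C@H](C/C=C(\C)C(C)=O)C(C)(C)O[Si](CC)(CC)CC
F2 | step 7 | bis(triethylsilyl) ether of cycloadduct 13 | CC[Si](CC)(CC)OCC1=CC[C@@](C)(C(C)=O)[C@@H]2C[C@H](C(C)(C)O[Si](CC)(CC)CC)CC[C@]21C
F3 | step 3 | ynoate methyl 5-[(3R)-5-methoxy-2,2-dimethyloxolan-3-yl]pent-2-ynoate | COC(=O)C#CCC[C@@H]1CC(OC)OC1(C)C
F4 | step 3 | iodo enoate methyl (2E)-2-iodo-5-[(3R)-5-methoxy-2,2-dimethyloxolan-3-yl]-3-methylpent-2-enoate | COC(=O)/C(I)=C(/C)CC[C@@H]1CC(OC)OC1(C)C
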